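Everything rests on cutting C1–C10 of seven-membered ring A. The feature exploited is that C7–C8(CH3)=C9–C10 of ring A is an isoprene-type chain whose two ends can both hang on C6, C7 by a C–C bond and C10 through the C6 oxygen, as a 4-methyl-3,6-dihydro-2H-pyran in which C6 is allylic to C5=C1 of cyclopentene ring B. Lithiation at C10 then starts an anionic [2,3]-Wittig shift that in one operation forms C1–C10, breaks C6–O, closes ring A onto ring B, builds quaternary C1 by chirality transfer from C6 and leaves oxygen on C10. Precursor 13 is this (6S)-cyclopentenyl dihydropyran with the C4 carbinol as its triethylsilyl ether.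

Key step: step 7

Remark on numbering: daucane numbering is used (C1 quaternary methyl carbon, C4 isopropyl carbinol, C5 ring-fusion CH, C6 anisoate carbon, C10 acetate carbon). Beta is the face of the C1 methyl group, and the target is (1S,4R,5S,6S,10S), which means 1-beta-CH3, 4-beta-OH, 5-alpha-H, 6-alpha-O, 10-beta-O.

Assumption: 1 is bought as the (S)-(+) enantiomer of high enantiomeric purity; natural lots can be scalemic, so the lot is checked by chiral GC.

Stereochemical audit:
- (S)-1 maps onto (4R).
- (6S)-13 leads to (1S,10R)-16.
- Step 7 creates C1 and C10 and erases C6.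
- C10 is inverted in steps 8 and 9.
- C5 and C6 are set in step 11.

Design remarks:
- From 9 to 19 the C4 silyl ether is tertiary and allylic to an electron-rich alkene, so no strong Brønsted or Lewis acid is used in that stretch.
- The C4 oxygen stays silylated in step 7. A free C4 alkoxide would chelate lithium together with the pyran oxygen and hold C6–O on the unproductive beta face.

Step 1
Reactants: 1 (S)-(+)-terpinen-4-ol
Product: 2 (S)-terpinen-4-yl triethylsilyl ether
Conditions: Et3SiOTf, 2,6-lutidine, CH2Cl2, 0 °C → rt
Reagents that add atoms: triethylsilyl triflate, CC[Si](CC)(CC)OS(=O)(=O)C(F)(F)F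
Why: Silylation of a tertiary alcohol by a silyl triflate and a hindered pyridine base is standard, it does not touch the C–O bond so C4 keeps its configuration, and the ether shuts off retro-aldol and dehydration pathways in steps 2 and 3.

Step 2
Reactants: 2 (S)-terpinen-4-yl triethylsilyl ether
Product: 4 (S)-3-isopropyl-6-oxo-3-(triethylsilyloxy)heptanal, via secondary ozonide 3 (not isolated)
Conditions: O3, CH2Cl2, −78 °C; then Me2S, −78 °C → rt
Reagents that add atoms: ozone, [O-][O+]=O
Why: Ozonolysis with reductive work-up (Criegee mechanism through ozonide 3) cleaves the only alkene into the C1 methyl ketone and the C6 aldehyde, and the silyl ether and C4 are inert to ozone and dimethyl sulfide.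

Step 3
Reactants: 4 (S)-3-isopropyl-6-oxo-3-(triethylsilyloxy)heptanal
Product: 6 (R)-5-isopropyl-2-methyl-5-(triethylsilyloxy)cyclopent-1-ene-1-carbaldehyde, via aldol adduct 5 (not isolated)
Conditions: dibenzylammonium trifluoroacetate (20 mol %), toluene, 50 °C
Reagents that add atoms: none
Why: Amine-salt-catalysed intramolecular aldol condensation in its 5-enolexo mode, the established course for 6-oxoheptanals, joins the aldehyde-derived enamine carbon C5 to the ketone carbon C1, and in the weakly acidic buffer water leaves from C1 of adduct 5 in preference to the poorly basic and hindered silyloxy group on C4, whose configuration is untouched.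

Step 4
Reactants: 6 (R)-5-isopropyl-2-methyl-5-(triethylsilyloxy)cyclopent-1-ene-1-carbaldehyde; 7 2-methylallylmagnesium chloride
Product: 9 (S)-1-[(R)-5-isopropyl-2-methyl-5-(triethylsilyloxy)cyclopent-1-en-1-yl]-3-methylbut-3-en-1-ol, via borinate ester 8 (not isolated)
Conditions: (−)-B-methoxydiisopinocampheylborane [(−)-Ipc2BOMe, from (+)-alpha-pinene], 7, Et2O, −78 °C → rt; 6, −78 °C; then NaOH, H2O2, 0 °C
Reagents that add atoms: 2-methylallylmagnesium chloride 7, CC(=C)C[Mg]Cl
Why: Brown asymmetric allylboration through a closed chair transition state: the reagent built from (+)-alpha-pinene adds its 2-methylallyl group to the Si face of conjugated aldehydes, and this reagent control, which normally overrides a stereocentre beta to the carbonyl carbon, sets (6S).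

Step 5
Reactants: 9 (6S)-homoallylic alcohol; 10 allyl acetate
Product: 12 (6S)-allyl ether of 9, via zinc alkoxide 11 (not isolated)
Conditions: Et2Zn (0.5 equiv), Pd(OAc)2 (5 mol %), 2-(di-tert-butylphosphino)biphenyl (7.5 mol %), 10, THF, rt
Reagents that add atoms: allyl acetate 10, C=CCOC(C)=O
Why: Palladium-catalysed allylic etherification (Tsuji–Trost type) allylates the weakly basic zinc alkoxide 11 at oxygen without touching C6, and it avoids the oxygen-to-oxygen silyl shift from C4 to C6 that a sodium or potassium alkoxide in a Williamson reaction would invite.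

Step 6
Reactants: 12 (6S)-allyl ether
Product: 13 (2S)-4-methyl-2-[(5R)-5-isopropyl-2-methyl-5-(triethylsilyloxy)cyclopent-1-en-1-yl]-3,6-dihydro-2H-pyran
Conditions: second-generation Grubbs catalyst (H2IMes)(PCy3)Cl2Ru=CHPh (3 mol %), CH2Cl2, reflux
Reagents that add atoms: none
Why: Ring-closing metathesis of a monosubstituted and a 1,1-disubstituted alkene to a six-membered ring with the trisubstituted C8=C9 alkene is routine, the tetrasubstituted C5=C1 alkene is inert to the catalyst, loss of ethene drives the closure and no stereocentre is touched.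

Step 7
Reactants: 13 cyclopentenyl dihydropyran
Product: 16 ring A dienol (1S,4R,10R)-10-hydroxy-4-(triethylsilyloxy)dauca-5,8-diene (10-alpha-OH), via C10-lithiated dihydropyran 14 (not isolated), via lithium alkoxide 15 (not isolated)
Conditions: s-BuLi (1.3 equiv), THF, −78 °C, then slowly to −30 °C; H2O
Reagents that add atoms: none
Why: Proposed new method: s-BuLi, pre-complexed to the ring oxygen, removes the pseudo-axial C10–H (allylic to C8=C9 and alpha to oxygen), and the oxyallyllithium 14 bonds through C10 to C1 while the C6–O bond breaks on the same face of the C6–C5=C1 allyl unit, a concerted six-electron anionic [2,3]-sigmatropic (Wittig) shift paid for by the change from carbanion to alkoxide 15. The closest known reaction types are the [2,3]-Wittig ring contraction of macrocyclic bis-allylic ethers and the Wittig shifts of small-ring alpha-lithio ethers that carry a vinyl group at the other alpha-carbon, but the shift has not been shown for a dihydropyran with a tetrasubstituted acceptor alkene. Ring A closes because C7–C8=C9 already ties C6 to C10: along the carbon tether it is a 7-endo-trig attack of C10 on C1=C5, run through the five-membered C10–O–C6–C5–C1 envelope, so the transition state is an 8-oxabicyclo[3.2.1]octadiene-like cage that needs the cyclopentenyl group pseudo-axial on the pyran. C1 is controlled by C6: only the rotamer with H6 next to C4 and C7 next to the C1 methyl can give the cis ring alkene C5=C6, and in the (6S) ether it holds the C6–O bond over the alpha face (the isopropyl side), so C10 arrives alpha and the methyl ends beta (1S). C10 is controlled by the cage, in which H10 must point outward, so O10 emerges alpha, trans to the methyl (10R), while the C6 stereocentre is consumed. The step needs lithiation at C10 rather than at C6, C7 or the ring B allylic sites and [2,3] rather than radical [1,2]/[1,4] shifts: C10 is the only CH2 that is both allylic and alpha to oxygen, C6–H is tertiary, lies in the nodal plane of C5=C1 and is buried between isopropyl and OSiEt3, and working from −78 °C disfavours elimination and homolysis.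

Step 8
Reactants: 16 ring A dienol
Product: 17 (1S,4R)-4-(triethylsilyloxy)dauca-5,8-dien-10-one
Conditions: Dess–Martin periodinane, NaHCO3, CH2Cl2, 0 °C
Reagents that add atoms: none
Why: Dess–Martin oxidation under bicarbonate buffer turns the hindered allylic alcohol into the enone without acid or base strong enough to enolise toward C7, which would start vinylogous loss of the C4 silyloxy group.

Step 9
Reactants: 17 dienone
Product: 18 (1S,4R,10S)-10-hydroxy-4-(triethylsilyloxy)dauca-5,8-diene (10-beta-OH)
Conditions: NaBH4, CeCl3·7H2O, MeOH, −78 → −40 °C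
Reagents that add atoms: none
Why: Luche 1,2-reduction delivers hydride to the enone carbonyl from the alpha face, anti to the angular C1 methyl as with ketones next to an angular methyl group in hydrindanones and decalones, which sets the 10-beta (10S) alcohol cis to the methyl.

Step 10
Reactants: 18 10-beta-alcohol
Product: 19 (1S,4R,10S)-10-acetoxy-4-(triethylsilyloxy)dauca-5,8-diene
Conditions: Ac2O, pyridine, 4-(dimethylamino)pyridine (cat.), CH2Cl2, 0 °C → rt
Reagents that add atoms: acetic anhydride, CC(=O)OC(C)=O
Why: Nucleophile-catalysed acylation of the only free hydroxyl group proceeds at oxygen and therefore with retention at C10.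

Step 11
Reactants: 19 dienyl acetate
Product: 21 (1S,4R,5S,6S,10S)-10-acetoxy-6-hydroxy-4-(triethylsilyloxy)dauc-8-ene, via C6 alkylborane 20 (not isolated)
Conditions: BH3·THF (1.2 equiv), THF, 0 °C → rt; then NaBO3·4H2O, THF/H2O, rt
Reagents that add atoms: sodium perborate, [Na+].[Na+].O[B-]1(O)OO[B-](O)(O)OO1
Why: Hydroboration–oxidation adds H to C5 and boron to the less substituted C6 in a syn fashion from the alpha face, because the beta face carries both the C1 methyl and the C4 silyloxy group and attack anti to the allylic C4–O bond is also preferred electronically, which sets 5-alpha-H and 6-alpha-OH (5S,6S) with retention in the perborate oxidation, while C8=C9 is slowed by its allylic acetate (the effect that sends electrophiles to the remote alkene of geranyl acetate) and neutral perborate spares the ester.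

Step 12
Reactants: 21 6-alpha-alcohol; 22 4-methoxybenzoyl chloride
Product: 23 (1S,4R,5S,6S,10S)-10-acetoxy-4-(triethylsilyloxy)dauc-8-en-6-yl 4-methoxybenzoate
Conditions: 22, Et3N, 4-(dimethylamino)pyridine, CH2Cl2, rt → 40 °C
Reagents that add atoms: 4-methoxybenzoyl chloride 22, COc1ccc(cc1)C(Cl)=O
Why: Nucleophile-catalysed acylation of the only free, secondary hydroxyl group occurs at oxygen with retention at C6, the C4 oxygen being still silylated and the acetate inert.

Step 13
Reactants: 23 silyl-protected diester
Product: 24 target (1S,4R,5S,6S,10S)-10-acetoxy-4-hydroxydauc-8-en-6-yl 4-methoxybenzoate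
Conditions: HF·pyridine, pyridine, THF, 0 °C → rt
Reagents that add atoms: none
Why: Fluoride-driven cleavage of the Si–O bond by buffered HF·pyridine is mild enough for both esters and for the now non-allylic tertiary alcohol, and being non-basic it causes no acyl shift and touches no stereocentre.

Compound list
1 | (S)-(+)-terpinen-4-ol | CC1=CC[C@](O)(C(C)C)CC1 | starting material
2 | (S)-terpinen-4-yl triethylsilyl ether | CC1=CC[C@](O[Si](CC)(CC)CC)(C(C)C)CC1 | intermediate
3 | secondary ozonide of 2 (bridgeheads undefined) | CC12CC[C@@](O[Si](CC)(CC)CC)(C(C)C)CC(OO1)O2 | intermediate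
4 | (S)-3-isopropyl-6-oxo-3-(triethylsilyloxy)heptanal | CC(=O)CC[C@@](O[Si](CC)(CC)CC)(C(C)C)CC=O | intermediate
5 | aldol adduct, 2-hydroxy-5-isopropyl-2-methyl-5-(triethylsilyloxy)cyclopentanecarbaldehyde (C1 and C5 undefined) | CC1(O)CC[C@@](O[Si](CC)(CC)CC)(C(C)C)C1C=O | intermediate
6 | (R)-5-isopropyl-2-methyl-5-(triethylsilyloxy)cyclopent-1-ene-1-carbaldehyde | CC1=C(C=O)[C@](O[Si](CC)(CC)CC)(C(C)C)CC1 | intermediate
7 | 2-methylallylmagnesium chloride | CC(=C)C[Mg]Cl | starting material
8 | diisopinocampheylborinate ester of 9 | CC(=C)C[C@H](OB([C@@H]1C[C@@H]2C[C@H]([C@H]1C)C2(C)C)[C@@H]1C[C@@H]2C[C@H]([C@H]1C)C2(C)C)C1=C(C)CC[C@@]1(O[Si](CC)(CC)CC)C(C)C | intermediate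
9 | (6S)-homoallylic alcohol | CC(=C)C[C@H](O)C1=C(C)CC[C@@]1(O[Si](CC)(CC)CC)C(C)C | intermediate
10 | allyl acetate | C=CCOC(C)=O | starting material
11 | zinc bis(alkoxide) of 9 | [Zn](O[C@@H](CC(C)=C)C1=C(C)CC[C@@]1(O[Si](CC)(CC)CC)C(C)C)O[C@@H](CC(C)=C)C1=C(C)CC[C@@]1(O[Si](CC)(CC)CC)C(C)C | intermediate
12 | (6S)-allyl ether of 9 | C=CCO[C@@H](CC(C)=C)C1=C(C)CC[C@@]1(O[Si](CC)(CC)CC)C(C)C | intermediate
13 | cyclopentenyl dihydropyran (6S,4R), key-step precursor | CC1=CCO[C@@H](C1)C1=C(C)CC[C@@]1(O[Si](CC)(CC)CC)C(C)C | intermediate
14 | C10-lithiated dihydropyran (delocalised oxyallyllithium, C10 undefined) | CC1=CC([Li])O[C@@H](C1)C1=C(C)CC[C@@]1(O[Si](CC)(CC)CC)C(C)C | intermediate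
15 | lithium alkoxide of 16 | C1=C2[C@](O[Si](CC)(CC)CC)(C(C)C)CC[C@]2(C)[C@H]([O-])C=C(C)C1.[Li+] | intermediate
16 | ring A dienol (1S,4R,10R), 10-alpha-OH, key-step product | C1=C2[C@](O[Si](CC)(CC)CC)(C(C)C)CC[C@]2(C)[C@H](O)C=C(C)C1 | intermediate
17 | dienone (1S,4R) | C1=C2[C@](O[Si](CC)(CC)CC)(C(C)C)CC[C@]2(C)C(=O)C=C(C)C1 | intermediate
18 | 10-beta-alcohol (1S,4R,10S) | C1=C2[C@](O[Si](CC)(CC)CC)(C(C)C)CC[C@]2(C)[C@@H](O)C=C(C)C1 | intermediate
19 | 10-beta-acetate (1S,4R,10S) | C1=C2[C@](O[Si](CC)(CC)CC)(C(C)C)CC[C@]2(C)[C@@H](OC(C)=O)C=C(C)C1 | intermediate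
20 | C6 alkylborane (6-alpha-BH2, 5-alpha-H) | B[C@H]1CC(C)=C[C@H](OC(C)=O)[C@@]2(C)CC[C@@](O[Si](CC)(CC)CC)(C(C)C)[C@H]12 | intermediate
21 | 6-alpha-alcohol (1S,4R,5S,6S,10S) | O[C@H]1CC(C)=C[C@H](OC(C)=O)[C@@]2(C)CC[C@@](O[Si](CC)(CC)CC)(C(C)C)[C@H]12 | intermediate
22 | 4-methoxybenzoyl chloride | COc1ccc(cc1)C(Cl)=O | starting material
23 | silyl-protected diester | COc1ccc(C(=O)O[C@H]2CC(C)=C[C@H](OC(C)=O)[C@@]3(C)CC[C@@](O[Si](CC)(CC)CC)(C(C)C)[C@H]23)cc1 | intermediate
24 | CNP0256979.3 | COc1ccc(C(=O)O[C@H]2CC(C)=C[C@H](OC(C)=O)[C@@]3(C)CC[C@@](O)(C(C)C)[C@H]23)cc1 | target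

Total step count: 13. Longest linear sequence: 13 steps (1 to 24).

Steps most likely to fail

Step 7. Lithiation may be slow or misdirected and be followed by base-induced opening of the pyran through beta-elimination across C7–C6. Homolytic [1,2]- or [1,4]-shifts may also overtake the strained bridged [2,3] pathway. The fallback forms the same C1–C10 bond but separates rearrangement from ring closure, using known chemistry only.
- It sets out from allyl ether 12. This is lithiated with s-BuLi (THF, −78 °C) on its unsubstituted allyl CH2, the established site in unsymmetrical bis-allylic ethers.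
- An ordinary acyclic [2,3]-Wittig rearrangement follows, with the same C6-to-C1 chirality transfer, and gives the trienol F1. Its C5=C6 alkene has C7 cis to C1, and its C10 configuration is irrelevant.
- Ring-closing metathesis with the second-generation Grubbs catalyst joins the vinyl and isopropenyl groups to give the C10-epimeric dienols F2.
- Dess–Martin oxidation erases C10 and comes back to the route at dienone 17.

Step 11. Hydroboration of C8=C9 may compete and be followed by loss of the neighbouring acetate, and facial selectivity at the hindered C5=C6 alkene may be poor. The fallback sets out from dienone 17, where C8=C9 is switched off by conjugation.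
- Buffered mCPBA should epoxidise only C5=C6, from the alpha face, to the epoxy enone F3.
- Luche reduction gives the epoxy alcohol F4, and acetylation gives the epoxy acetate F5.
- Reductive epoxide opening uses titanocene monochloride Cp2TiCl (trivalent titanium, made from Cp2TiCl2 and Mn) with 1,4-cyclohexadiene as hydrogen-atom source. It cleaves the C5–O bond to the tertiary radical and keeps the 6-alpha oxygen.
- Hydrogen-atom transfer to the alpha face of C5, which is what this fallback requires and which is not assured, then comes back to the route at alcohol 21.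

Step 4. Facial selectivity may be poor or addition sluggish if the hindered chiral aldehyde erodes reagent control, and a wrong C6 configuration would be passed on to C1 in step 7. The fallback sets out from aldehyde 6.
- Uncontrolled addition of 7 (THF, −78 °C) gives the C6-epimeric alcohols F6.
- Dess–Martin oxidation gives the cross-conjugated ketone F7.
- Corey–Bakshi–Shibata reduction treats the cyclopentenyl group as the large substituent. It uses (R)-1-methyl-3,3-diphenyltetrahydro-1H,3H-pyrrolo[1,2-c][1,3,2]oxazaborole and catecholborane at −78 °C.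
- This comes back to the route at (6S)-alcohol 9.

Further compounds
F1 | step 7 | trienol, (1S,4R)-1-(1-hydroxyallyl)-1-methyl-4-isopropyl-4-(triethylsilyloxy)-5-(3-methylbut-3-enylidene)cyclopentane (daucane numbering), C7 cis to C1, C10 undefined | C=CC(O)[C@@]1(C)CC[C@@](O[Si](CC)(CC)CC)(C(C)C)/C1=C/CC(C)=C
F2 | step 7 | ring A dienols, C10 epimer mixture | C1=C2[C@](O[Si](CC)(CC)CC)(C(C)C)CC[C@]2(C)C(O)C=C(C)C1
F3 | step 11 | 5-alpha,6-alpha-epoxy enone | O1[C@H]2CC(C)=CC(=O)[C@@]3(C)CC[C@@](O[Si](CC)(CC)CC)(C(C)C)[C@]123
F4 | step 11 | 5-alpha,6-alpha-epoxy 10-beta-alcohol | O1[C@H]2CC(C)=C[C@H](O)[C@@]3(C)CC[C@@](O[Si](CC)(CC)CC)(C(C)C)[C@]123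
F5 | step 11 | 5-alpha,6-alpha-epoxy 10-beta-acetate | O1[C@H]2CC(C)=C[C@H](OC(C)=O)[C@@]3(C)CC[C@@](O[Si](CC)(CC)CC)(C(C)C)[C@]123
F6 | step 4 | homoallylic alcohols, C6 epimer mixture | CC(=C)CC(O)C1=C(C)CC[C@@]1(O[Si](CC)(CC)CC)C(C)C
F7 | step 4 | C6 ketone, 1-[(R)-5-isopropyl-2-methyl-5-(triethylsilyloxy)cyclopent-1-en-1-yl]-3-methylbut-3-en-1-one | CC(=C)CC(=O)C1=C(C)CC[C@@]1(O[Si](CC)(CC)CC)C(C)C
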